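**Retrosynthetic overview**

1. Ring A (C4a, C5, C6, C7, C8, C8a) carries only the two para hydroxyls at C5 and C8 and hydrogen at C6 and C7, so it maps onto a symmetric four-carbon diene.
2. The target is traced back (silyl ether cleavage, loss of ethene, enolization–oxidation) to a bicyclo[2.2.2]octene cycloadduct, in which an ethano bridge between C5 and C8 is a traceless leaving group.
3. The cycloadduct is cut at C4a–C5 and C8a–C8 into the side-chain benzoquinone 8 and 1,4-bis(trimethylsilyloxy)cyclohexa-1,3-diene 10, the latter from cyclohexane-1,4-dione.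
4. Quinone 8 comes from 2,5-dimethoxybenzaldehyde by asymmetric allylboration (sets C1' as R), cross-metathesis, isobutyrylation and oxidative demethylation.
5. Ring order: ring B is the benzene ring of the aldehyde, oxidized to the quinone; ring A is the only ring built, closed in the cycloaddition and aromatized last.

Key step: step 6

Remark on stereochemistry: adduct 11 and the bridged compounds 12 and 13 should each form as a pair of diastereomers that differ only in the sense of the bicyclic unit relative to C1'. One of each pair is drawn, both are carried on together, and the difference vanishes in step 8.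

Remark on the diene: silylation of 9 is expected to give 10 together with its unconjugated 1,4-diene isomer, which cannot take part in step 6; the mixture is used in excess.

**Route**

Step 1
Reactants: 1 2,5-dimethoxybenzaldehyde
Product: 3 (1R)-1-(2,5-dimethoxyphenyl)but-3-en-1-ol, via borinate ester 2 (not isolated)
Conditions: (+)-Ipc2BOMe [from (−)-α-pinene], allylMgBr, Et2O, −78 °C → rt; then 1, −78 °C; then NaOH, H2O2, H2O, rt
Reagents that add atoms: allylmagnesium bromide, C=CC[Mg]Br (allyl source, transferred through (+)-B-allyldiisopinocampheylborane, C=CCB([C@H]1C[C@H]2C[C@@H]([C@@H]1C)C2(C)C)[C@H]1C[C@H]2C[C@@H]([C@@H]1C)C2(C)C); (+)-B-methoxydiisopinocampheylborane, COB([C@H]1C[C@H]2C[C@@H]([C@@H]1C)C2(C)C)[C@H]1C[C@H]2C[C@@H]([C@@H]1C)C2(C)C (its atoms stay only in intermediate 2)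
Why: Brown asymmetric allylboration, in which the allyl group is delivered through a closed chair transition state and the isopinocampheyl groups derived from (−)-α-pinene direct it to the Re face of the aryl aldehyde, should set C1' as R, and oxidative work-up cleaves borinate 2.

Step 2
Reactants: 3 (1R)-1-(2,5-dimethoxyphenyl)but-3-en-1-ol; 4 2-methylbut-2-ene
Product: 5 (1R)-1-(2,5-dimethoxyphenyl)-4-methylpent-3-en-1-ol
Conditions: 4 (large excess), second-generation Grubbs catalyst RuCl2(=CHPh)(H2IMes)(PCy3) (cat.), CH2Cl2, 35 °C, sealed vessel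
Reagents that add atoms: 2-methylbut-2-ene (4), CC=C(C)C
Why: Olefin cross-metathesis of a terminal alkene with 2-methylbut-2-ene transfers an isopropylidene unit and releases propene, a standard way to turn an allyl group into a prenyl-type alkene that leaves the free carbinol and its configuration untouched.

Step 3
Reactants: 5 (1R)-1-(2,5-dimethoxyphenyl)-4-methylpent-3-en-1-ol; 6 isobutyric anhydride
Product: 7 (1R)-1-(2,5-dimethoxyphenyl)-4-methylpent-3-en-1-yl 2-methylpropanoate
Conditions: 6, Et3N, DMAP (cat.), CH2Cl2, 0 °C → rt
Reagents that add atoms: isobutyric anhydride (6), CC(C)C(=O)OC(=O)C(C)C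
Why: DMAP-catalysed acylation through the N-acylpyridinium ion esterifies the secondary benzylic alcohol at oxygen, so the C–O bond of the stereocentre is not broken and the R configuration is kept.

Step 4
Reactants: 7 (1R)-1-(2,5-dimethoxyphenyl)-4-methylpent-3-en-1-yl 2-methylpropanoate
Product: 8 2-[(1R)-1-(isobutyryloxy)-4-methylpent-3-enyl]-1,4-benzoquinone
Conditions: (NH4)2Ce(NO3)6, MeCN–H2O, 0 °C, short reaction time, dark
Reagents that add atoms: water, O (supplies both quinone oxygens)
Why: Oxidative demethylation of a 1,4-dimethoxyarene by tetravalent cerium runs through the arene radical cation with water as the oxygen source, is fast at 0 °C, and is known to tolerate isolated trisubstituted alkenes and benzylic esters.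

Step 5
Reactants: 9 cyclohexane-1,4-dione
Product: 10 1,4-bis(trimethylsilyloxy)cyclohexa-1,3-diene
Conditions: TMSOTf, Et3N, Et2O, 0 °C → rt; distil, use at once
Reagents that add atoms: trimethylsilyl trifluoromethanesulfonate, C[Si](C)(C)OS(=O)(=O)C(F)(F)F
Why: Double silyl enol ether formation with a silyl triflate and a tertiary amine (soft enolization) under equilibrating conditions should favour the conjugated 1,3-diene, in which the two enol ether double bonds are in conjugation.

Step 6
Reactants: 8 2-[(1R)-1-(isobutyryloxy)-4-methylpent-3-enyl]-1,4-benzoquinone; 10 1,4-bis(trimethylsilyloxy)cyclohexa-1,3-diene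
Product: 11 endo cycloadduct, 2-[(1R)-1-(isobutyryloxy)-4-methylpent-3-enyl]-5,8-bis(trimethylsilyloxy)-4a,5,8,8a-tetrahydro-5,8-ethanonaphthalene-1,4-dione
Conditions: 10 (excess), toluene, 0 °C → rt, Ar, dark; concentrate under high vacuum, no aqueous work-up
Reagents that add atoms: 1,4-bis(trimethylsilyloxy)cyclohexa-1,3-diene (10), C[Si](C)(C)OC1=CC=C(O[Si](C)(C)C)CC1
Why: The diene 10, made electron-rich by its two silyloxy groups, and the electron-poor quinone 8 combine in a concerted, suprafacial, normal-electron-demand [4+2] cycloaddition, the closest known reaction type being the Diels–Alder addition of 1-oxygenated cyclohexa-1,3-dienes to quinones. Ring A is closed as a six-membered carbocycle by intermolecular [4+2] annulation, the bonds C4a–C5 and C8a–C8 forming together, so that ring A arises inside a bicyclo[2.2.2]oct-2-ene whose ethano bridge is the later leaving group. The cis relation of the hydrogens at C4a and C8a follows from suprafacial addition to the cis double bond of the quinone, the configurations at C5 and C8 are tied to them by the bridged geometry, and the endo orientation (ene-dione ring syn to the new C6=C7 bond) follows from secondary orbital overlap. The facial sense relative to the side-chain centre C1' is not controlled and need not be, since all four new centres disappear on aromatization. The selectivity that matters is the site selectivity between the two quinone double bonds, and it is secured by the branched substituent on C2, which shields the C2=C3 bond and makes it less electron-poor than the unsubstituted C5=C6 bond. No regiochemical question arises because the diene is constitutionally symmetric.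

Step 7
Reactants: 11 endo cycloadduct
Product: 13 2-[(1R)-1-(isobutyryloxy)-4-methylpent-3-enyl]-5,8-bis(trimethylsilyloxy)-5,8-dihydro-5,8-ethanonaphthalene-1,4-dione, via bridged hydroquinone 12 (not isolated)
Conditions: Et3N (cat.), Ag2O, MgSO4, CH2Cl2, 0 °C → rt, dark; filter through Celite
Reagents that add atoms: none
Why: Base-catalysed enolization of the cis-fused ene-dione moves the two ring-fusion hydrogens to oxygen to give hydroquinone 12, which the monovalent silver oxide present from the start oxidizes at once to the quinone (enolization–oxidation of a quinone Diels–Alder adduct), while β-elimination of the bridgehead silyloxy groups is excluded because it would need a bridgehead double bond.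

Step 8
Reactants: 13 bridged naphthoquinone
Product: 14 2-[(1R)-1-(isobutyryloxy)-4-methylpent-3-enyl]-5,8-bis(trimethylsilyloxy)-1,4-naphthoquinone
Conditions: toluene, 110 °C, Ar, dark, BHT (cat.)
Reagents that add atoms: none
Why: In this Alder–Rickert retro-Diels–Alder reaction the bicyclo[2.2.2]octa-2,5-diene expels its ethano bridge as ethene because the ring left behind is a benzene ring, a cycloreversion that bridgehead oxygen donors and the fused quinone are known to ease and that removes the last bicyclic stereocentres.

Step 9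
Reactants: 14 bis(trimethylsilyl) ether of the target
Product: 15 isobutyrylshikonin, (1R)-1-(5,8-dihydroxy-1,4-dioxo-1,4-dihydronaphthalen-2-yl)-4-methylpent-3-enyl 2-methylpropanoate
Conditions: HCl (cat.), THF–H2O, 0 °C
Reagents that add atoms: none
Why: Acid-catalysed hydrolysis of aryl trimethylsilyl ethers is very fast, the more so peri to a carbonyl group, and frees the two hydrogen-bonded naphthazarin hydroxyls under conditions that should leave the secondary isobutyrate, the alkene and C1' alone.

**Compound list**

1 | 2,5-dimethoxybenzaldehyde | COc1ccc(OC)c(C=O)c1 | starting material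
2 | (1R)-1-(2,5-dimethoxyphenyl)but-3-en-1-yl diisopinocampheylborinate | C=CC[C@@H](OB([C@H]1C[C@H]2C[C@@H]([C@@H]1C)C2(C)C)[C@H]1C[C@H]2C[C@@H]([C@@H]1C)C2(C)C)c1cc(OC)ccc1OC | intermediate (not isolated)
3 | (1R)-1-(2,5-dimethoxyphenyl)but-3-en-1-ol | C=CC[C@@H](O)c1cc(OC)ccc1OC | intermediate
4 | 2-methylbut-2-ene | CC=C(C)C | starting material
5 | (1R)-1-(2,5-dimethoxyphenyl)-4-methylpent-3-en-1-ol | CC(C)=CC[C@@H](O)c1cc(OC)ccc1OC | intermediate
6 | isobutyric anhydride | CC(C)C(=O)OC(=O)C(C)C | starting material
7 | (1R)-1-(2,5-dimethoxyphenyl)-4-methylpent-3-en-1-yl 2-methylpropanoate | CC(C)=CC[C@@H](OC(=O)C(C)C)c1cc(OC)ccc1OC | intermediate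
8 | 2-[(1R)-1-(isobutyryloxy)-4-methylpent-3-enyl]-1,4-benzoquinone | CC(C)=CC[C@@H](OC(=O)C(C)C)C1=CC(=O)C=CC1=O | intermediate
9 | cyclohexane-1,4-dione | O=C1CCC(=O)CC1 | starting material
10 | 1,4-bis(trimethylsilyloxy)cyclohexa-1,3-diene | C[Si](C)(C)OC1=CC=C(O[Si](C)(C)C)CC1 | intermediate
11 | endo cycloadduct, 2-[(1R)-1-(isobutyryloxy)-4-methylpent-3-enyl]-5,8-bis(trimethylsilyloxy)-4a,5,8,8a-tetrahydro-5,8-ethanonaphthalene-1,4-dione; cis ring fusion, ring-fusion hydrogens syn to the ethano bridge (one of two facial diastereomers drawn) | CC(C)=CC[C@@H](OC(=O)C(C)C)C1=CC(=O)[C@@H]2[C@H](C1=O)[C@@]1(O[Si](C)(C)C)CC[C@]2(O[Si](C)(C)C)C=C1 | intermediate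
12 | 2-[(1R)-1-(isobutyryloxy)-4-methylpent-3-enyl]-5,8-bis(trimethylsilyloxy)-5,8-dihydro-5,8-ethanonaphthalene-1,4-diol (one of two diastereomers drawn) | CC(C)=CC[C@@H](OC(=O)C(C)C)c1cc(O)c2c(c1O)[C@@]1(O[Si](C)(C)C)CC[C@]2(O[Si](C)(C)C)C=C1 | intermediate (not isolated)
13 | 2-[(1R)-1-(isobutyryloxy)-4-methylpent-3-enyl]-5,8-bis(trimethylsilyloxy)-5,8-dihydro-5,8-ethanonaphthalene-1,4-dione (one of two diastereomers drawn) | CC(C)=CC[C@@H](OC(=O)C(C)C)C1=CC(=O)C2=C(C1=O)[C@@]1(O[Si](C)(C)C)CC[C@]2(O[Si](C)(C)C)C=C1 | intermediate
14 | 2-[(1R)-1-(isobutyryloxy)-4-methylpent-3-enyl]-5,8-bis(trimethylsilyloxy)-1,4-naphthoquinone | CC(C)=CC[C@@H](OC(=O)C(C)C)C1=CC(=O)c2c(O[Si](C)(C)C)ccc(O[Si](C)(C)C)c2C1=O | intermediate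
15 | isobutyrylshikonin | CC(C)=CC[C@@H](OC(=O)C(C)C)C1=CC(=O)c2c(O)ccc(O)c2C1=O | target

**Step count**

Total steps: 9. Longest linear sequence: 8 (steps 1 to 4, then 6 to 9); step 5 is the one-step side branch.

**Steps most likely to fail**

Step 6. The bridgehead trimethylsilyl ethers of the adduct may be lost during handling. The freed β-hydroxy ketone can then open by retro-aldol cleavage of C4a–C5 or C8a–C8. Hydride transfer from the diene to the quinone, or conjugate addition of the silyl enol ether, may also compete with cycloaddition. The fallback changes the protecting-group plan so that the adduct becomes an isolable, chromatographable compound. It sets out from diketone 9 and quinone 8. Silylation of 9 with TBSOTf and Et3N should give 1,4-bis(tert-butyldimethylsilyloxy)cyclohexa-1,3-diene F1. Cycloaddition of F1 with 8 in toluene should give the tert-butyldimethylsilyl endo cycloadduct F2, which can be purified. Treatment as in step 7 should pass through the bridged hydroquinone F3 to the bridged quinone F4. Heating in toluene should expel ethene to give the 5,8-bis(tert-butyldimethylsilyloxy)naphthoquinone F5. HF·pyridine in THF at 0 °C should cleave the two peri aryl silyl ethers, and the fallback comes back to the route at target 15.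

Step 7. Hydroquinone 12 carries a free phenol ortho to the acyloxyalkyl group. Under base it may expel isobutyrate through an ortho-quinone methide before it is oxidized, which would cost the ester and the configuration at C1'. Enolization of the bridged ene-dione may also be slow. The fallback never frees the phenol. It sets out from adduct 11: TMSOTf and Et3N in CH2Cl2 at −78 → 0 °C should enolize and silylate both carbonyl groups to give the 1,4,5,8-tetrakis(trimethylsilyloxy)-5,8-dihydro-5,8-ethanonaphthalene F6. Oxidative desilylation of the two aryl silyl ethers with pyridinium chlorochromate [C5H5NH][CrO3Cl] in dry CH2Cl2 (known for hydroquinone bis-silyl ethers) should give the quinone directly, and the fallback comes back at bridged quinone 13.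

Step 8. The cycloreversion may need a temperature at which the side chain suffers, by thermal ene reaction between the prenyl group and the quinone, loss of isobutyric acid, or polymerization. The fallback uses a diene whose bridge opens without heat or oxidant. It sets out from quinone 8. Succinic anhydride with TMSCl, Et3N and ZnCl2 (cat.) in MeCN should give 2,5-bis(trimethylsilyloxy)furan F7. Cycloaddition of F7 at the same unsubstituted double bond of 8 forms the same C4a–C5 and C8a–C8 bonds and should give the oxygen-bridged adduct F8. Dilute HCl in THF–H2O at 0 °C should hydrolyse the bis-ketal bridge to the 4a,8a-dihydronaphthalene-1,4,5,8-tetrone F9. This should tautomerize at once to the naphthazarin, and the fallback comes back at target 15.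

**Further compounds**

F1 | step 6 | 1,4-bis(tert-butyldimethylsilyloxy)cyclohexa-1,3-diene | CC(C)(C)[Si](C)(C)OC1=CC=C(O[Si](C)(C)C(C)(C)C)CC1
F2 | step 6 | endo cycloadduct, 2-[(1R)-1-(isobutyryloxy)-4-methylpent-3-enyl]-5,8-bis(tert-butyldimethylsilyloxy)-4a,5,8,8a-tetrahydro-5,8-ethanonaphthalene-1,4-dione (one of two facial diastereomers) | CC(C)=CC[C@@H](OC(=O)C(C)C)C1=CC(=O)[C@@H]2[C@H](C1=O)[C@@]1(O[Si](C)(C)C(C)(C)C)CC[C@]2(O[Si](C)(C)C(C)(C)C)C=C1
F3 | step 6 | 2-[(1R)-1-(isobutyryloxy)-4-methylpent-3-enyl]-5,8-bis(tert-butyldimethylsilyloxy)-5,8-dihydro-5,8-ethanonaphthalene-1,4-diol | CC(C)=CC[C@@H](OC(=O)C(C)C)c1cc(O)c2c(c1O)[C@@]1(O[Si](C)(C)C(C)(C)C)CC[C@]2(O[Si](C)(C)C(C)(C)C)C=C1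
F4 | step 6 | 2-[(1R)-1-(isobutyryloxy)-4-methylpent-3-enyl]-5,8-bis(tert-butyldimethylsilyloxy)-5,8-dihydro-5,8-ethanonaphthalene-1,4-dione | CC(C)=CC[C@@H](OC(=O)C(C)C)C1=CC(=O)C2=C(C1=O)[C@@]1(O[Si](C)(C)C(C)(C)C)CC[C@]2(O[Si](C)(C)C(C)(C)C)C=C1
F5 | step 6 | 2-[(1R)-1-(isobutyryloxy)-4-methylpent-3-enyl]-5,8-bis(tert-butyldimethylsilyloxy)-1,4-naphthoquinone | CC(C)=CC[C@@H](OC(=O)C(C)C)C1=CC(=O)c2c(O[Si](C)(C)C(C)(C)C)ccc(O[Si](C)(C)C(C)(C)C)c2C1=O
F6 | step 7 | (1R)-4-methyl-1-[1,4,5,8-tetrakis(trimethylsilyloxy)-5,8-dihydro-5,8-ethanonaphthalen-2-yl]pent-3-enyl 2-methylpropanoate | CC(C)=CC[C@@H](OC(=O)C(C)C)c1cc(O[Si](C)(C)C)c2c(c1O[Si](C)(C)C)[C@@]1(O[Si](C)(C)C)CC[C@]2(O[Si](C)(C)C)C=C1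
F7 | step 8 | 2,5-bis(trimethylsilyloxy)furan | C[Si](C)(C)Oc1ccc(O[Si](C)(C)C)o1
F8 | step 8 | 2-[(1R)-1-(isobutyryloxy)-4-methylpent-3-enyl]-5,8-bis(trimethylsilyloxy)-4a,5,8,8a-tetrahydro-5,8-epoxynaphthalene-1,4-dione (ring centres not assigned, all transient) | CC(C)=CC[C@@H](OC(=O)C(C)C)C1=CC(=O)C2C(C1=O)C1(O[Si](C)(C)C)C=CC2(O[Si](C)(C)C)O1
F9 | step 8 | 2-[(1R)-1-(isobutyryloxy)-4-methylpent-3-enyl]-4a,8a-dihydronaphthalene-1,4,5,8-tetrone (ring-fusion centres not assigned, transient tautomer of 15) | CC(C)=CC[C@@H](OC(=O)C(C)C)C1=CC(=O)C2C(C1=O)C(=O)C=CC2=O
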